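**Compound numbers used throughout**

1 2,4-dihydroxyacetophenone; 2 its 4-O-pivalate; 3 the enaminone; 4 the 3-iodochromone; 5 trimethylsilylacetylene; 6 the silylalkyne; 7 the terminal alkyne; 8 the 1-stannylvinyl chromone; 9 dimethyl squarate; 10 the hydroxycyclobutenone; 11 the chlorocyclobutenone; 12, 13 and 14 the unisolated intermediates of the benzannulation (coupled cyclobutenone, dienylketene, cyclohexadienone); 15 the ring-B phenol; 16 the catechol; 17 3-chloro-3-methylbut-1-yne; 18 the propargyl ether; 19 the 7-O-pivalate of the target; 20 the target. Ring B atoms are C1' to C6'; ring D atoms are O1'', C2'', C3'' and C4''.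

## Analysis of the target

Compound 20 is a 7-hydroxyisoflavone. Ring A (the benzo ring with the C7 hydroxyl) and ring C (the 4-pyranone) form a chromen-4-one whose C3 carries ring B, and ring B is fused through C2' and C3' to a 2,2-dimethyl-2H-pyran, ring D. Ring B is pentasubstituted: C1' holds the chromone, C2' the alkene carbon C4'' of ring D, C3' the ring-D oxygen, C4' a free hydroxyl and C5' a methoxy group; only C6' carries hydrogen. There is no stereocentre, and the one alkene that could have geometry lies in ring D and is cis by necessity, so every selectivity question is one of regiochemistry or chemoselectivity. The sensitive sites are C2 of the chromone (it adds hydroxide, thiolates and unhindered amines with opening of ring C), the tertiary allylic and benzylic ether of ring D (it ionises under protic and Lewis acids, and its alkene is lost on hydrogenation), and the oxidisable trioxygenated arene. The difficulty is ring B: three neighbouring oxygens must end as three different functions (ring ether, free phenol, methyl ether) beside an aryl–chromone bond flanked by a ring-D carbon, which is awkward to reach by substitution on a preformed benzene and makes a late biaryl-type coupling hindered. The plan rests on the fact that ring B need not exist at the start: C3' with its oxygen, C4', C5' and C6' correspond to the carbonyl carbon, the two alkoxy-bearing alkene carbons and the sp3 carbon of a 2,3-dialkoxycyclobut-2-enone, and C1' and C2' are the two carbons of a vinyl group that already carries the chromone on its inner carbon.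

## Retrosynthetic reasoning

**20 from 19.** Only the acyl–oxygen bond at C7 is cut. The C7 hydroxyl is the most acidic phenol of the molecule and would compete in every O-alkylation, so it stays masked from the first step to the last. A hindered ester is chosen because it has to pass cross-coupling, desilylation, hydrostannation, Lewis-acid demethylation and O-alkylation under base. The forward reaction only has to transesterify an aryl ester without opening ring C.

**19 from 18.** Ring D is opened at the C2'–C4'' bond and the ring oxygen is left on C3' as a tertiary propargyl ether, which gives 18. Forward, this is the aromatic propargyl Claisen rearrangement with its follow-up hydrogen shift and oxa-electrocyclisation. Cutting here and not at O1''–C2'' keeps the ring closure free of acid, and C2' is the only unsubstituted carbon ortho to O3', so the sigmatropic shift has a single outlet. Ring D is thereby reduced to an ether of a phenol.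

**18 from 16 and 17.** The O3'–C ether bond is cut to the catechol 16 and the tertiary chloride 17. The plan relies on the difference between the two hydroxyls of 16: the 3'-hydroxyl has one ortho neighbour and sits meta to the methoxy group, so it is the more accessible and slightly the more acidic, whereas the 4'-hydroxyl is wedged between two oxygens. A bulky tertiary electrophile should therefore go to O3' without a protecting group on O4'; a selective protection of O4' cannot be defended, because any mono-protection would follow the same bias and land on O3'. The forward step must deliver the monoether at O3'.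

**16 from 15.** The retrosynthetic step puts a methyl group back on O4'. A methyl ether is accepted there because 15 then has two identical alkoxy groups and maps onto a cyclobutenone from the symmetrical squarate 9. Forward, one of two methyl ethers must go; the 4'-methoxy is the one beside the free 3'-hydroxyl and the central, twisted member of the oxygen triad, so a Lewis acid anchored on the phenol is delivered to it. This step is placed before ring D exists because the ether of ring D would not survive it.

**15 from 8 and 11 (key disconnection).** Two bonds of ring B are cut, C1'–C6' and C2'–C3', which leads to the stannane 8 and the chlorocyclobutenone 11. Forward, cross-coupling gives 12, ring opening gives 13, electrocyclisation gives 14 and enolisation gives 15. These bonds are chosen because cutting them removes the whole problem of placing five substituents on a benzene ring: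
- the carbonyl carbon of 11 becomes C3' and supplies the one free hydroxyl exactly where ring D is attached later;
- the two methoxy carbons become C4' and C5';
- the chlorine-bearing carbon becomes the unsubstituted C6';
- the CH2 of the vinyl group becomes the free C2' needed for the Claisen step.

A cut at C3–C1' alone would leave the pentasubstituted ring to be made separately. The forward step must join C4 of 11 to the tin-bearing carbon of 8 and then let heat do the rest.

**8 from 7, 6, 4 and 5.** Stannane 8 is cut at the C–Sn bond to the terminal alkyne 7, since Markovnikov hydrostannation is the shortest access to a 1-substituted vinylstannane. Alkyne 7 comes from its silyl derivative 6, and 6 from iodide 4 and alkyne 5 by cutting the C3–C(sp) bond (Sonogashira coupling). The C3–I bond of a chromone couples readily, and the alkyne brings in both vinyl carbons at once.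

**4 from 3, 2 and 1.** Iodide 4 is opened at O1–C2 and C3–I to the enaminone 3 (iodocyclisation), 3 is cut at its C=C bond to the methyl ketone 2, and 2 at the ester to 1. Ring C is thus built on a bought ring A, with the C7 oxygen acylated first, where the chelated 2-hydroxyl makes the acylation selective.

**11 from 10 and 9.** Chloride 11 is traced to alcohol 10 (C–Cl to C–O) and 10 to 9 (C–H to C=O). Because 9 is symmetrical the hydride reduction has no regiochemical question, and the exchange at C4 is a hydroxyl-to-halide substitution that must be run without acid.

## Alternatives that were turned down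

**Alternative 1:** Ring D by sulfur extrusion.
- Disconnection: the C3''=C4'' double bond is replaced by a CH2–SO2–CH2 bridge, so the precursor is the seven-membered cyclic sulfone A2 (6-bromo-8-methoxy-9-(methoxymethoxy)-2,2-dimethyl-2,3-dihydro-5H-1,4-benzoxathiepine 4,4-dioxide).
- Forward key step: a one-pot Ramberg–Bäcklund reaction (CBr2F2 as halogen source, KOH on Al2O3) halogenates the benzylic carbon next to sulfur, the opposite carbanion closes to an episulfone, and extrusion of the sulfonyl bridge contracts the ring to the chromene A1 (5-bromo-7-methoxy-8-(methoxymethoxy)-2,2-dimethyl-2H-chromene).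
- For it: the alkene appears exactly where the sulfone was, without heat or acid, the ring forces the cis geometry, and the two phenolic oxygens are already differentiated. On this one point, a mild and position-defined installation of the ring-D alkene, it is stronger than the thermal Claisen cascade used here.
- Against it: A2 already contains the complete pentasubstituted benzene (bromine, CH2S, tertiary alkyl ether, acetal-protected oxygen and methoxy on five neighbouring carbons) and a tertiary alkyl aryl ether. Neither is easy to make, so the real problem of the target is moved into the preparation of A2. After A1, ring C must still be attached at a bromide flanked by the peri alkene carbon, a hindered coupling on an acid-sensitive chromene, followed by two deprotections.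
- Comparison: the chosen strategy builds that benzene ring with its substituents in the right order in one operation from two fragments that are each a few steps from bought material, and needs no hindered coupling.

**Alternative 2:** Ring C closed last by a Parham cyclisation.
- Disconnection: the C4–C4a bond; the precursor is the enol ether ester A4 (methyl (Z)-3-[2-bromo-5-(triisopropylsilyloxy)phenoxy]-2-[7-methoxy-2,2-dimethyl-8-(triisopropylsilyloxy)-2H-chromen-5-yl]acrylate), with ring A attached through O1 and the ester carbon as the future C4.
- Forward key step: bromine–lithium exchange with tert-butyllithium at low temperature gives the aryllithium at C4a, which acylates itself on the cis ester with loss of the ester alkoxy group and gives the isoflavone A3 (3-[7-methoxy-2,2-dimethyl-8-(triisopropylsilyloxy)-2H-chromen-5-yl]-7-(triisopropylsilyloxy)chromen-4-one).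
- For it: the closure of ring C is regiochemically unambiguous and cold, and both silyl ethers of A3 would fall in one mild desilylation. Its end game is shorter and gentler than the demethylation, alkylation and rearrangement needed here, and on that point it is the stronger plan.
- Against it: A4 presupposes the finished ring B/ring D unit as an arylacetic ester, so the pentasubstituted arene must be assembled beforehand by other means. The acrylate is a Michael acceptor and its ester an electrophile for the alkyllithium, so exchange has to outrun conjugate and carbonyl addition. Only the Z isomer can cyclise, and β-aryloxyacrylates isomerise easily.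
- Comparison: the chosen strategy buys rings A and C cheaply through three standard steps and spends its key step on ring B, which is where the difficulty lies.

**Alternative 3:** Ring D closed by oxidative formation of the C3'–O bond.
- Disconnection: the C3'–O1'' bond; the precursor A6 (3-{4-hydroxy-2-[(Z)-3-hydroxy-3-methylbut-1-en-1-yl]-5-methoxyphenyl}-4-oxo-4H-chromen-7-yl acetate) has hydrogen at C3' and the side chain on C2'.
- Forward key step: PhI(OAc)2 (trivalent iodine) in hexafluoroisopropanol turns the C4' phenol into a phenoxenium-type species, the tertiary hydroxyl attacks C3' through a six-membered transition state, and loss of the C3' proton rearomatises to A5 (3-(8-hydroxy-7-methoxy-2,2-dimethyl-2H-chromen-5-yl)-4-oxo-4H-chromen-7-yl acetate).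
- For it: the C3' oxygen is introduced by C–H functionalisation with the 4'-hydroxyl free throughout, so the two ortho oxygens never have to be told apart and no demethylation is needed. In redox and protecting-group economy it is better than the chosen route.
- Against it: a 2-methoxyphenol under such conditions is normally attacked at the methoxy-bearing carbon (here C5') to give an ortho-quinone monoketal, or at the para carbon C1', and nothing in A6 except the tether favours C3'. A5 is more electron-rich than A6 and would be oxidised further. The tertiary allylic alcohol can ionise in the acidic medium, and the Z alkene, which needs its own stereoselective step, can isomerise out of reach.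
- Comparison: the chosen strategy gives up a late C–H oxidation but fixes the C3' oxygen with certainty, because it is the ketene oxygen of 13.

Key step: step 9

Remark: 20 has no stereocentre; 10, 11 and 12 are racemic, and their single stereocentre ends as the aromatic carbon C6', so no configuration has to be set or kept.

## Route

Step 1
Reactants: 1 2,4-dihydroxyacetophenone
Product: 2 4-acetyl-3-hydroxyphenyl pivalate
Conditions: PivCl (1.05 equiv), Et3N, CH2Cl2, 0 °C
Reagents that add atoms: pivaloyl chloride, CC(C)(C)C(=O)Cl
Why: The 2-hydroxyl is locked in a hydrogen bond to the acetyl carbonyl and is far less nucleophilic, so O-acylation under amine base should take the 4-hydroxyl only. The hindered ester is chosen to survive every later step up to the last.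

Step 2
Reactants: 2 4-acetyl-3-hydroxyphenyl pivalate
Product: 3 4-[(2E)-3-(dimethylamino)prop-2-enoyl]-3-hydroxyphenyl pivalate
Conditions: Me2NCH(OMe)2, toluene, 80 °C
Reagents that add atoms: N,N-dimethylformamide dimethyl acetal, COC(OC)N(C)C
Why: Enaminone formation by condensation of the methyl ketone with the amide acetal supplies the future C2 of ring C. The E isomer is the conjugated, chelate-stabilised one, and its geometry is lost in the next step anyway.

Step 3
Reactants: 3 4-[(2E)-3-(dimethylamino)prop-2-enoyl]-3-hydroxyphenyl pivalate
Product: 4 3-iodo-4-oxo-4H-chromen-7-yl pivalate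
Conditions: I2, CHCl3, rt
Reagents that add atoms: iodine, II
Why: Iodocyclisation of a 2-hydroxyaryl enaminone: iodine attacks the nucleophilic α-carbon, the phenol closes on the iminium carbon and dimethylamine is expelled, giving the 3-iodochromone directly.

Step 4
Reactants: 4 3-iodo-4-oxo-4H-chromen-7-yl pivalate; 5 trimethylsilylacetylene
Product: 6 4-oxo-3-[(trimethylsilyl)ethynyl]-4H-chromen-7-yl pivalate
Conditions: PdCl2(PPh3)2 (cat.), CuI (cat.), Et3N, THF, rt
Reagents that add atoms: none
Why: Sonogashira coupling; the electron-poor vinylic C3–I bond should add to palladium at room temperature, and a tertiary amine base cannot add to C2 of the chromone.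

Step 5
Reactants: 6 4-oxo-3-[(trimethylsilyl)ethynyl]-4H-chromen-7-yl pivalate
Product: 7 3-ethynyl-4-oxo-4H-chromen-7-yl pivalate
Conditions: Bu4NF, AcOH, THF, 0 °C
Reagents that add atoms: none
Why: Fluoride-induced protodesilylation of the alkynylsilane. Buffering with acetic acid keeps the medium non-basic, so neither the aryl ester nor C2 of the chromone should be attacked.

Step 6
Reactants: 7 3-ethynyl-4-oxo-4H-chromen-7-yl pivalate
Product: 8 4-oxo-3-[1-(tributylstannyl)vinyl]-4H-chromen-7-yl pivalate
Conditions: Bu3SnH, Mo(CO)3(CNtBu)3 (cat.), hydroquinone (cat.), THF, 55 °C
Reagents that add atoms: tributyltin hydride, CCCC[SnH](CCCC)CCCC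
Why: Hydrostannation of a terminal alkyne catalysed by Mo(CO)3(CNtBu)3 (zerovalent molybdenum) places tin on the internal carbon, a preference reinforced by the electron-poor chromonyl substituent. Hydroquinone suppresses the radical chain that would put tin on the terminal carbon.

Step 7
Reactants: 9 dimethyl squarate
Product: 10 rac-4-hydroxy-2,3-dimethoxycyclobut-2-en-1-one
Conditions: LiAlH(OtBu)3, THF, −20 → 0 °C; then H2O
Reagents that add atoms: none
Why: 1,2-Reduction of one of the two equivalent carbonyls of the squarate by a mild, bulky hydride, which should stop at the hydroxy ketone. The new stereocentre is racemic and is erased in step 9.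

Step 8
Reactants: 10 rac-4-hydroxy-2,3-dimethoxycyclobut-2-en-1-one
Product: 11 rac-4-chloro-2,3-dimethoxycyclobut-2-en-1-one
Conditions: PPh3, CCl4, CH2Cl2, 0 °C → rt; used at once
Reagents that add atoms: tetrachloromethane, ClC(Cl)(Cl)Cl
Why: Appel reaction: the oxyphosphonium ion is displaced by chloride at C4, which is activated as an α-keto and allylic position. The neutral medium avoids the acid-induced ionisation that would destroy the dialkoxycyclobutenone.

Step 9
Reactants: 8 4-oxo-3-[1-(tributylstannyl)vinyl]-4H-chromen-7-yl pivalate; 11 rac-4-chloro-2,3-dimethoxycyclobut-2-en-1-one
Product: 15 3-(3-hydroxy-4,5-dimethoxyphenyl)-4-oxo-4H-chromen-7-yl pivalate, via 4-alkenylcyclobutenone 12 (not isolated), via dienylketene 13 (not isolated), via cyclohexadienone 14 (not isolated)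
Conditions: Pd2(dba)3 (cat.), tri(2-furyl)phosphine, CuI (cat.), 1,4-dioxane, 50 °C, then 100 °C
Reagents that add atoms: none
Why: Zerovalent palladium from Pd2(dba)3 and the weakly donating tri(2-furyl)phosphine inserts into the C4–Cl bond of 11, activated as an α-chloro ketone and an allylic chloride, to give an oxocyclobutenyl palladium chloride; transmetalation from tin, helped by CuI because the tin-bearing carbon of 8 is branched, and reductive elimination at C4 form the C6'–C1' bond and give 12. On warming, 12 undergoes conrotatory four-electron ring opening to a vinylketene; only the rotamer with the chromonylvinyl group turned inward, 13, has the ketene carbon within reach of the vinyl CH2, and the outward isomer recloses to 12, so the equilibrium drains through 13. Disrotatory six-electron electrocyclisation of 13, a thermal hexatriene closure in which one terminus is the ketene carbon, forms the C2'–C3' bond and the six-membered carbocycle as dienone 14, and enolisation to the aromatic phenol 15 makes the sequence irreversible. The closest known reaction type is the Stille coupling of 4-chlorocyclobutenones with alkenylstannanes followed by thermal benzannulation to phenols, applied here to a stannane that carries a chromone. No stereocentre is formed, and the racemic centre of 11 becomes the aromatic C6'. Three selectivities are needed: coupling at C4 and not at C2 of the cyclobutenyl fragment, secured because only bond formation at C4 regenerates the conjugated vinylogous ester; attachment through the tin-bearing inner vinyl carbon and not the CH2 terminus, secured by the position of tin and by copper-accelerated transmetalation; and the placement of hydroxyl, methoxy and methoxy on C3', C4' and C5', which follows from the constitution of 11 because its carbonyl carbon can only become C3'. The aryl pivalate and the chromone should be inert under these neutral conditions.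

Step 10
Reactants: 15 3-(3-hydroxy-4,5-dimethoxyphenyl)-4-oxo-4H-chromen-7-yl pivalate
Product: 16 3-(3,4-dihydroxy-5-methoxyphenyl)-4-oxo-4H-chromen-7-yl pivalate
Conditions: BCl3, CH2Cl2, −78 → 0 °C; then H2O
Reagents that add atoms: none
Why: Ortho-hydroxyl-directed Lewis-acid demethylation: the 3'-phenol forms an aryloxydichloroborane that binds the neighbouring 4'-methoxy oxygen, which is also the central, twisted one of the triad, and chloride removes the methyl group to leave a five-membered cyclic borate that is hydrolysed on work-up. The 5'-methoxy group, the pivalate and the chromone should be untouched at low temperature, and ring D is not yet present.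

Step 11
Reactants: 16 3-(3,4-dihydroxy-5-methoxyphenyl)-4-oxo-4H-chromen-7-yl pivalate; 17 3-chloro-3-methylbut-1-yne
Product: 18 3-{4-hydroxy-3-methoxy-5-[(2-methylbut-3-yn-2-yl)oxy]phenyl}-4-oxo-4H-chromen-7-yl pivalate
Conditions: K2CO3, KI (cat.), acetone, 55 °C, argon
Reagents that add atoms: none
Why: Williamson-type O-alkylation with a tertiary propargylic chloride under copper-free conditions, so that the catechol is neither chelated nor oxidised. The 3'-hydroxyl is the less hindered one (one ortho neighbour against two) and, being meta to the methoxy group, slightly the more acidic, and the bulky electrophile should amplify this preference. The remaining 4'-hydroxyl is flanked on both sides and hydrogen-bonded, so a second alkylation is not expected.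

Step 12
Reactants: 18 3-{4-hydroxy-3-methoxy-5-[(2-methylbut-3-yn-2-yl)oxy]phenyl}-4-oxo-4H-chromen-7-yl pivalate
Product: 19 3-(8-hydroxy-7-methoxy-2,2-dimethyl-2H-chromen-5-yl)-4-oxo-4H-chromen-7-yl pivalate
Conditions: N,N-diethylaniline, 160 °C
Reagents that add atoms: none
Why: Aromatic propargyl Claisen rearrangement: the [3,3] shift goes to C2', the only free position ortho to O3', and enolisation, 1,5-hydrogen shift and oxa-six-electron electrocyclisation then close the 2,2-dimethyl-2H-pyran. The geminal methyl groups accelerate the sigmatropic step, and the neutral thermal conditions spare the ester and the free 4'-phenol.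

Step 13
Reactants: 19 3-(8-hydroxy-7-methoxy-2,2-dimethyl-2H-chromen-5-yl)-4-oxo-4H-chromen-7-yl pivalate
Product: 20 7-hydroxy-3-(8-hydroxy-7-methoxy-2,2-dimethyl-2H-chromen-5-yl)-4H-chromen-4-one
Conditions: NaOMe (2.2 equiv), MeOH–THF, 0 °C → rt; then AcOH
Reagents that add atoms: none
Why: Transesterification of the aryl ester by methoxide; the first equivalent is taken up by the 4'-phenol and the second cleaves the pivalate. The 7-phenoxide that forms deactivates C2 of ring C towards further attack, and ring D is inert to base.

## Compound list

1 | 2,4-dihydroxyacetophenone | CC(=O)c1ccc(O)cc1O | starting material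
2 | 4-acetyl-3-hydroxyphenyl pivalate | CC(=O)c1ccc(OC(=O)C(C)(C)C)cc1O | intermediate
3 | 4-[(2E)-3-(dimethylamino)prop-2-enoyl]-3-hydroxyphenyl pivalate | CN(C)/C=C/C(=O)c1ccc(OC(=O)C(C)(C)C)cc1O | intermediate
4 | 3-iodo-4-oxo-4H-chromen-7-yl pivalate | CC(C)(C)C(=O)Oc1ccc2c(c1)occ(I)c2=O | intermediate
5 | trimethylsilylacetylene | C#C[Si](C)(C)C | starting material
6 | 4-oxo-3-[(trimethylsilyl)ethynyl]-4H-chromen-7-yl pivalate | CC(C)(C)C(=O)Oc1ccc2c(c1)occ(C#C[Si](C)(C)C)c2=O | intermediate
7 | 3-ethynyl-4-oxo-4H-chromen-7-yl pivalate | CC(C)(C)C(=O)Oc1ccc2c(c1)occ(C#C)c2=O | intermediate
8 | 4-oxo-3-[1-(tributylstannyl)vinyl]-4H-chromen-7-yl pivalate | C=C([Sn](CCCC)(CCCC)CCCC)c1coc2cc(OC(=O)C(C)(C)C)ccc2c1=O | intermediate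
9 | dimethyl squarate (3,4-dimethoxycyclobut-3-ene-1,2-dione) | COC1=C(OC)C(=O)C1=O | starting material
10 | rac-4-hydroxy-2,3-dimethoxycyclobut-2-en-1-one | O=C1C(OC)=C(OC)C1O | intermediate
11 | rac-4-chloro-2,3-dimethoxycyclobut-2-en-1-one | O=C1C(OC)=C(OC)C1Cl | intermediate
12 | rac-3-[1-(2,3-dimethoxy-4-oxocyclobut-2-en-1-yl)vinyl]-4-oxo-4H-chromen-7-yl pivalate (not isolated) | C=C(C1C(OC)=C(OC)C1=O)c1coc2cc(OC(=O)C(C)(C)C)ccc2c1=O | intermediate
13 | 3-[(3E)-4,5-dimethoxy-6-oxohexa-1,3,5-trien-2-yl]-4-oxo-4H-chromen-7-yl pivalate (dienylketene, not isolated) | O=C=C(OC)/C(OC)=C\C(=C)c1coc2cc(OC(=O)C(C)(C)C)ccc2c1=O | intermediate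
14 | 3-(3,4-dimethoxy-5-oxocyclohexa-1,3-dien-1-yl)-4-oxo-4H-chromen-7-yl pivalate (not isolated) | O=C1CC(c2coc3cc(OC(=O)C(C)(C)C)ccc3c2=O)=CC(OC)=C1OC | intermediate
15 | 3-(3-hydroxy-4,5-dimethoxyphenyl)-4-oxo-4H-chromen-7-yl pivalate | CC(C)(C)C(=O)Oc1ccc2c(c1)occ(-c1cc(O)c(OC)c(OC)c1)c2=O | intermediate
16 | 3-(3,4-dihydroxy-5-methoxyphenyl)-4-oxo-4H-chromen-7-yl pivalate | CC(C)(C)C(=O)Oc1ccc2c(c1)occ(-c1cc(O)c(O)c(OC)c1)c2=O | intermediate
17 | 3-chloro-3-methylbut-1-yne | CC(C)(Cl)C#C | starting material
18 | 3-{4-hydroxy-3-methoxy-5-[(2-methylbut-3-yn-2-yl)oxy]phenyl}-4-oxo-4H-chromen-7-yl pivalate | CC(C)(C)C(=O)Oc1ccc2c(c1)occ(-c1cc(OC)c(O)c(OC(C)(C)C#C)c1)c2=O | intermediate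
19 | 3-(8-hydroxy-7-methoxy-2,2-dimethyl-2H-chromen-5-yl)-4-oxo-4H-chromen-7-yl pivalate | COc1cc(-c2coc3cc(OC(=O)C(C)(C)C)ccc3c2=O)c2c(c1O)OC(C)(C)C=C2 | intermediate
20 | 7-hydroxy-3-(8-hydroxy-7-methoxy-2,2-dimethyl-2H-chromen-5-yl)-4H-chromen-4-one | COc1cc(-c2coc3cc(O)ccc3c2=O)c2c(c1O)OC(C)(C)C=C2 | target

## Step count and least certain steps

Total: 13 steps. Longest linear sequence: 11 steps (steps 1 to 6 and 9 to 13); steps 7 and 8 are a two-step branch that joins at step 9.

**Step 9 (key step).** The most likely failure is slow transmetalation at the branched, tin-bearing carbon of 8. Protodestannylation, coupling through the CH2 terminus (cine substitution, which would put the chromone ortho to the new hydroxyl) or decay of 11 by ionisation could then compete. A second possibility is interception of the ketene by traces of moisture before it cyclises. Fallback: ring B is not built but bought and attached by a biaryl-type coupling. 5-Bromo-2,3-dimethoxyphenol F1 is converted by Miyaura borylation (B2pin2, Pd(dppf)Cl2, KOAc, dioxane, 80 °C) into 2,3-dimethoxy-5-(4,4,5,5-tetramethyl-1,3,2-dioxaborolan-2-yl)phenol F2. Suzuki coupling of F2 with iodide 4 (Pd(dppf)Cl2, K3PO4, dioxane–water, 60 °C) gives 15. This path sets out from 4 and rejoins the route at 15.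

**Step 8.** Departure of the C4 leaving group, assisted by the C2 methoxy group, followed by loss of the O-methyl group would drain material to a cyclobutenedione; attack of chloride at C2 in an SN2' sense leads the same way. Fallback: the chloride is avoided. Alcohol 10 is acylated (ClCO2Me, pyridine, CH2Cl2, −20 °C) to 2,3-dimethoxy-4-oxocyclobut-2-en-1-yl methyl carbonate F3, which is a poorer leaving group on its own but is ionised by zerovalent palladium. Stille coupling of this allylic-type carbonate with 8 (Pd2(dba)3, tri(2-furyl)phosphine, dioxane, 50 → 100 °C) gives 12 in the flask, which goes on to 15 as in step 9. This path sets out from 10 and rejoins at 12.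

**Step 6.** Loss of regiocontrol (tin delivered to the terminal carbon by a radical pathway or by incomplete catalyst control) and conjugate reduction of the C2=C3 bond of the chromone by the tin hydride are the likely problems. Fallback: tin is introduced by substitution instead of addition. Bromoboration of 7 with B-bromo-9-borabicyclo[3.3.1]nonane (CH2Cl2, 0 °C) and protonolysis with AcOH in the same flask give 3-(1-bromovinyl)-4-oxo-4H-chromen-7-yl pivalate F4, with bromine on the internal carbon. Palladium-catalysed stannylation (Pd(PPh3)4, (Bu3Sn)2, toluene, 90 °C) converts F4 into 8. This path sets out from 7 and rejoins at 8.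

**Step 11.** Alkylation at O4' instead of, or in addition to, O3', and oxidative degradation of the catecholate are the risks. Fallback: ring D is made from 16 in one operation whose regiochemistry is fixed by constitution. Annulation with 3-methylbut-2-enal (ethylenediammonium diacetate cat., xylene, 130 °C) proceeds by Knoevenagel-type C-alkylation at C2', dehydration to an ortho-quinone methide and oxa-electrocyclisation. Only the 3'-hydroxyl has a free ortho carbon, so only the wanted ring can close. The path sets out from 16 and rejoins at 19, bypassing 18; it passes through no new isolable compound (entry F0).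

## Further compounds

F1 | step 9 | 5-bromo-2,3-dimethoxyphenol | COc1cc(Br)cc(O)c1OC
F2 | step 9 | 2,3-dimethoxy-5-(4,4,5,5-tetramethyl-1,3,2-dioxaborolan-2-yl)phenol | COc1cc(B2OC(C)(C)C(C)(C)O2)cc(O)c1OC
F3 | step 8 | 2,3-dimethoxy-4-oxocyclobut-2-en-1-yl methyl carbonate | COC(=O)OC1C(OC)=C(OC)C1=O
F4 | step 6 | 3-(1-bromovinyl)-4-oxo-4H-chromen-7-yl pivalate | C=C(Br)c1coc2cc(OC(=O)C(C)(C)C)ccc2c1=O
F0 | step 11 | none | none
A1 | alternative 1 | 5-bromo-7-methoxy-8-(methoxymethoxy)-2,2-dimethyl-2H-chromene | COCOc1c(OC)cc(Br)c2C=CC(C)(C)Oc12
A2 | alternative 1 | 6-bromo-8-methoxy-9-(methoxymethoxy)-2,2-dimethyl-2,3-dihydro-5H-1,4-benzoxathiepine 4,4-dioxide | COCOc1c(OC)cc(Br)c2CS(=O)(=O)CC(C)(C)Oc12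
A3 | alternative 2 | 3-[7-methoxy-2,2-dimethyl-8-(triisopropylsilyloxy)-2H-chromen-5-yl]-7-(triisopropylsilyloxy)chromen-4-one | CC(C)[Si](C(C)C)(C(C)C)Oc1ccc2c(c1)occ(-c1cc(OC)c(O[Si](C(C)C)(C(C)C)C(C)C)c3OC(C)(C)C=Cc13)c2=O
A4 | alternative 2 | methyl (Z)-3-[2-bromo-5-(triisopropylsilyloxy)phenoxy]-2-[7-methoxy-2,2-dimethyl-8-(triisopropylsilyloxy)-2H-chromen-5-yl]acrylate | COC(=O)/C(=C\Oc1cc(O[Si](C(C)C)(C(C)C)C(C)C)ccc1Br)c1cc(OC)c(O[Si](C(C)C)(C(C)C)C(C)C)c2OC(C)(C)C=Cc12
A5 | alternative 3 | 3-(8-hydroxy-7-methoxy-2,2-dimethyl-2H-chromen-5-yl)-4-oxo-4H-chromen-7-yl acetate | CC(=O)Oc1ccc2c(c1)occ(-c1cc(OC)c(O)c3OC(C)(C)C=Cc13)c2=O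
A6 | alternative 3 | 3-{4-hydroxy-2-[(Z)-3-hydroxy-3-methylbut-1-en-1-yl]-5-methoxyphenyl}-4-oxo-4H-chromen-7-yl acetate | CC(=O)Oc1ccc2c(c1)occ(-c1cc(OC)c(O)cc1/C=C\C(C)(C)O)c2=O
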